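**Retrosynthetic overview**

- The strategy rests on the benzene ring with oxygen on C1 and C3 and the C17 chain on C5. C4, C5, C6 and C1 with its oxygen come from a 3-alkylcyclobutenone; C2 and C3 with its oxygen come from ethoxyacetylene.
- Resorcinol ring ⇒ cyclobutenone 15 + ethoxyacetylene 16 (4π opening, [2+2], 4π opening, 6π closure). The benzene ring is the only ring formed in the route; the four-membered ring is bought in 12.
- 15 ⇒ Grignard reagent of bromide 11 + 3-ethoxycyclobutenone 12 (1,2-addition, acid-induced carbonyl transposition).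
- Z-C8'=C9' ⇒ alkyne (Lindlar). C9'–C10' ⇒ dianion of non-8-yn-1-ol 7 + iodide 6. C15' comes from (S)-1,2-epoxybutane 2, with C13'–C14' made by Cu-catalysed Grignard opening.
- End game: fluoride desilylation, then non-protic boron iodide cleavage of the aryl ethyl ether (thiolate dealkylation is avoided because a ring phenoxide suppresses it).

Key step: step 8

Assumption: 3-ethoxycyclobut-2-en-1-one (12), the ketene/ethoxyacetylene [2+2] adduct, is taken as a purchased catalogue compound.

Abbreviation used in names: R = (8Z,15S)-15-(tert-butyldimethylsilyloxy)heptadec-8-en-1-yl.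

**Step 1**
Reactants: 1 1-bromo-4-chlorobutane; 2 (S)-1,2-epoxybutane
Product: 4 (3S)-8-chlorooctan-3-ol, via 4-chlorobutylmagnesium bromide 3 (not isolated)
Conditions: Mg, THF, 20–25 °C; then CuI (10 mol %), 2, −30 → 0 °C; aq. NH4Cl
Reagents that add atoms: none
Why: Magnesium inserts into C–Br much faster than into C–Cl, and the copper-catalysed SN2 epoxide opening by the Grignard reagent occurs at the unsubstituted CH2, so the C–O stereocentre of 2 is carried into 4 unchanged as (S).

**Step 2**
Reactants: 4 (3S)-8-chlorooctan-3-ol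
Product: 5 tert-butyl{[(3S)-8-chlorooctan-3-yl]oxy}dimethylsilane
Conditions: TBSCl, imidazole, DMF, rt
Reagents that add atoms: tert-butyldimethylsilyl chloride (TBSCl), CC(C)(C)[Si](C)(C)Cl
Why: Imidazole-promoted silylation of the secondary alcohol masks the only acidic proton before the organometallic steps and does not touch the stereocentre.

**Step 3**
Reactants: 5 tert-butyl{[(3S)-8-chlorooctan-3-yl]oxy}dimethylsilane
Product: 6 tert-butyl{[(3S)-8-iodooctan-3-yl]oxy}dimethylsilane
Conditions: NaI, butan-2-one, reflux
Reagents that add atoms: sodium iodide, [Na+].[I-]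
Why: Finkelstein exchange, driven by precipitation of NaCl, turns the unreactive primary chloride into an iodide suited to acetylide alkylation under neutral conditions that the silyl ether tolerates.

**Step 4**
Reactants: 7 non-8-yn-1-ol; 6 tert-butyl{[(3S)-8-iodooctan-3-yl]oxy}dimethylsilane
Product: 9 (15S)-15-(tert-butyldimethylsilyloxy)heptadec-8-yn-1-ol, via dilithium alkynolate 8 (not isolated)
Conditions: 7 (1.3 equiv), n-BuLi (2.6 equiv), THF/DMPU, −40 → 0 °C; then 6, 0 °C → rt; aq. NH4Cl
Reagents that add atoms: none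
Why: In this acetylide alkylation of an alkynol dianion the lithium acetylide is far more nucleophilic than the lithium alkoxide, so the primary iodide should be attacked at carbon and no hydroxyl protection is needed.

**Step 5**
Reactants: 9 (15S)-15-(tert-butyldimethylsilyloxy)heptadec-8-yn-1-ol
Product: 10 (8Z,15S)-15-(tert-butyldimethylsilyloxy)heptadec-8-en-1-ol
Conditions: H2 (1 atm), Lindlar catalyst, quinoline, EtOAc/hexane, rt
Reagents that add atoms: none
Why: Lindlar semihydrogenation delivers both hydrogens to one face of the alkyne on the poisoned palladium surface, which sets the Z geometry of C8=C9 and stops at the alkene.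

**Step 6**
Reactants: 10 (8Z,15S)-15-(tert-butyldimethylsilyloxy)heptadec-8-en-1-ol
Product: 11 (8Z,15S)-1-bromo-15-(tert-butyldimethylsilyloxy)heptadec-8-ene
Conditions: CBr4, PPh3, CH2Cl2, 0 °C
Reagents that add atoms: carbon tetrabromide, BrC(Br)(Br)Br
Why: The Appel reaction converts the primary alcohol into the bromide by SN2 under near-neutral conditions that leave the secondary silyl ether and the Z-alkene alone.

**Step 7**
Reactants: 11 (8Z,15S)-1-bromo-15-(tert-butyldimethylsilyloxy)heptadec-8-ene; 12 3-ethoxycyclobut-2-en-1-one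
Product: 15 3-[(8Z,15S)-15-(tert-butyldimethylsilyloxy)heptadec-8-en-1-yl]cyclobut-2-en-1-one, via alkylmagnesium bromide 13 (not isolated), via ethoxycyclobutenol 14 (not isolated)
Conditions: Mg, THF, 45 °C; then 12, THF, −78 → −20 °C; then 1 M HCl, 0 °C
Reagents that add atoms: water, O
Why: Grignard formation, 1,2-addition to the carbonyl of the vinylogous ester 12 and acid-induced loss of ethanol with carbonyl transposition (Stork–Danheiser-type sequence, the new carbonyl oxygen coming from water) give the 3-alkylcyclobutenone, and the brief cold dilute acid should not cleave the secondary silyl ether or move the Z-alkene.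

**Step 8**
Reactants: 15 3-[(8Z,15S)-15-(tert-butyldimethylsilyloxy)heptadec-8-en-1-yl]cyclobut-2-en-1-one; 16 ethoxyacetylene
Product: 21 3-ethoxy-5-[(8Z,15S)-15-(tert-butyldimethylsilyloxy)heptadec-8-en-1-yl]phenol, via vinylketene 17 (not isolated), via vinylcyclobutenone 18 (not isolated), via dienylketene 19 (not isolated), via cyclohexadienone 20 (not isolated)
Conditions: 16 (3 equiv, hexane solution), toluene, 80 °C, sealed tube
Reagents that add atoms: none
Why: At 80 °C cyclobutenone 15 opens by a conrotatory 4π electrocyclic reaction to vinylketene 17, whose ketene C=C bond adds the ynol ether in a [2+2] cycloaddition to give 4-vinylcyclobutenone 18; this opens again (4π, reversible, so the geometry needed for closure is replenished) to dienylketene 19, which closes by thermal disrotatory 6π electrocyclisation to cyclohexadienone 20 and tautomerises to phenol 21. The closest known reaction type is the Danheiser benzannulation of cyclobutenones with alkoxyacetylenes, which gives resorcinol monoethers. The one ring formed is the benzene ring: C1–C2 and C3–C4 arise in the [2+2] step and the ring is closed at C1–C6 by the 6π electrocyclisation. No stereocentre is created in the product (the sp3 ring carbon of 18 is a transient, uncontrolled centre that is erased), and C15 and the Z-alkene take no part. The selectivity needed is the regiochemistry of the [2+2] step, secured by the polarisation of the partners: the nucleophilic CH terminus of ethoxyacetylene bonds to the electrophilic ketene carbonyl carbon, so OEt ends meta to OH with the chain-bearing carbon of 15 at C5. Chemoselectivity rests on the electron-rich ynol ether, used in excess, being a far better ketene trap than the isolated Z-alkene, and the neutral thermal conditions spare the silyl ether.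

**Step 9**
Reactants: 21 3-ethoxy-5-[(8Z,15S)-15-(tert-butyldimethylsilyloxy)heptadec-8-en-1-yl]phenol
Product: 22 3-ethoxy-5-[(8Z,15S)-15-hydroxyheptadec-8-en-1-yl]phenol
Conditions: TBAF, THF, rt; aq. NH4Cl
Reagents that add atoms: none
Why: Fluoride-induced desilylation cleaves only the Si–O bond, so the C15 configuration and the Z-alkene are retained.

**Step 10**
Reactants: 22 3-ethoxy-5-[(8Z,15S)-15-hydroxyheptadec-8-en-1-yl]phenol
Product: 24 hansfordiol G 5-[(8Z,15S)-15-hydroxyheptadec-8-en-1-yl]benzene-1,3-diol, via tris-borinate 23 (not isolated)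
Conditions: 9-I-9-BBN (4 equiv), 2,6-di-tert-butylpyridine (2.5 equiv), CH2Cl2/hexane, 0 °C → rt; then ethanolamine
Reagents that add atoms: none
Why: In this B-iodo-9-BBN ether cleavage both hydroxyls first become borinates (the HI released is held by the hindered pyridine, which cannot bind boron), the boron Lewis acid then coordinates the ethoxy oxygen and iodide removes the ethyl group by SN2, a non-protic dealkylation of the kind that leaves isolated Z-alkenes of alkenylresorcinol ethers intact and is not stopped by the oxygen already freed on the ring; the C15–O bond is not broken, so its configuration is kept, and ethanolamine releases the triol from boron.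

**Compound list**

1 | 1-bromo-4-chlorobutane | ClCCCCBr | starting material
2 | (S)-1,2-epoxybutane | CC[C@H]1CO1 | starting material
3 | 4-chlorobutylmagnesium bromide | ClCCCC[Mg]Br | intermediate
4 | (3S)-8-chlorooctan-3-ol | CC[C@H](O)CCCCCCl | intermediate
5 | tert-butyl{[(3S)-8-chlorooctan-3-yl]oxy}dimethylsilane | CC[C@H](O[Si](C)(C)C(C)(C)C)CCCCCCl | intermediate
6 | tert-butyl{[(3S)-8-iodooctan-3-yl]oxy}dimethylsilane | CC[C@H](O[Si](C)(C)C(C)(C)C)CCCCCI | intermediate
7 | non-8-yn-1-ol | C#CCCCCCCCO | starting material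
8 | dilithium salt of non-8-yn-1-ol (C-lithio acetylide, O-lithio alkoxide) | [Li]C#CCCCCCCCO[Li] | intermediate
9 | (15S)-15-(tert-butyldimethylsilyloxy)heptadec-8-yn-1-ol | CC[C@H](O[Si](C)(C)C(C)(C)C)CCCCCC#CCCCCCCCO | intermediate
10 | (8Z,15S)-15-(tert-butyldimethylsilyloxy)heptadec-8-en-1-ol | CC[C@H](O[Si](C)(C)C(C)(C)C)CCCCC/C=C\CCCCCCCO | intermediate
11 | (8Z,15S)-1-bromo-15-(tert-butyldimethylsilyloxy)heptadec-8-ene | CC[C@H](O[Si](C)(C)C(C)(C)C)CCCCC/C=C\CCCCCCCBr | intermediate
12 | 3-ethoxycyclobut-2-en-1-one | CCOC1=CC(=O)C1 | starting material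
13 | R–MgBr, [(8Z,15S)-15-(tert-butyldimethylsilyloxy)heptadec-8-en-1-yl]magnesium bromide | CC[C@H](O[Si](C)(C)C(C)(C)C)CCCCC/C=C\CCCCCCC[Mg]Br | intermediate
14 | 3-ethoxy-1-R-cyclobut-2-en-1-ol (both configurations at the carbinol carbon) | CC[C@H](O[Si](C)(C)C(C)(C)C)CCCCC/C=C\CCCCCCCC1(O)CC(OCC)=C1 | intermediate
15 | 3-[(8Z,15S)-15-(tert-butyldimethylsilyloxy)heptadec-8-en-1-yl]cyclobut-2-en-1-one | CC[C@H](O[Si](C)(C)C(C)(C)C)CCCCC/C=C\CCCCCCCC1=CC(=O)C1 | intermediate
16 | ethoxyacetylene | CCOC#C | starting material
17 | vinylketene O=C=CH–C(R)=CH2 | CC[C@H](O[Si](C)(C)C(C)(C)C)CCCCC/C=C\CCCCCCCC(=C)C=C=O | intermediate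
18 | 3-ethoxy-4-[1-R-ethenyl]cyclobut-2-en-1-one (racemic at C4 of the ring) | CC[C@H](O[Si](C)(C)C(C)(C)C)CCCCC/C=C\CCCCCCCC(=C)C1C(OCC)=CC1=O | intermediate
19 | dienylketene O=C=CH–C(OEt)=CH–C(R)=CH2, ketene arm and C(R)=CH2 group cis on the central double bond | CC[C@H](O[Si](C)(C)C(C)(C)C)CCCCC/C=C\CCCCCCCC(=C)/C=C(OCC)\C=C=O | intermediate
20 | 3-ethoxy-5-R-cyclohexa-2,4-dien-1-one | CC[C@H](O[Si](C)(C)C(C)(C)C)CCCCC/C=C\CCCCCCCC1=CC(OCC)=CC(=O)C1 | intermediate
21 | 3-ethoxy-5-[(8Z,15S)-15-(tert-butyldimethylsilyloxy)heptadec-8-en-1-yl]phenol | CC[C@H](O[Si](C)(C)C(C)(C)C)CCCCC/C=C\CCCCCCCc1cc(O)cc(OCC)c1 | intermediate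
22 | 3-ethoxy-5-[(8Z,15S)-15-hydroxyheptadec-8-en-1-yl]phenol | CC[C@H](O)CCCCC/C=C\CCCCCCCc1cc(O)cc(OCC)c1 | intermediate
23 | tris(9-borabicyclo[3.3.1]nonan-9-yl) borinate of the triol (both phenolic oxygens and the C15 oxygen on boron) | CC[C@H](OB1C2CCCC1CCC2)CCCCC/C=C\CCCCCCCc1cc(OB2C3CCCC2CCC3)cc(OB2C3CCCC2CCC3)c1 | intermediate
24 | hansfordiol G, 5-[(8Z,15S)-15-hydroxyheptadec-8-en-1-yl]benzene-1,3-diol | CC[C@H](O)CCCCC/C=C\CCCCCCCc1cc(O)cc(O)c1 | target

**Step count**

Total: 10 steps. Longest linear sequence: 10 steps (steps 1–10 from 1 and 2; compounds 7, 12 and 16 enter as purchased materials).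

**Steps most likely to fail**

Step 8. The volatile ynol ether may be lost by evaporation or by retro-ene fragmentation to ketene and ethylene, and the vinylketene may dimerise or polymerise faster than it is captured in the bimolecular [2+2] step. The fallback buys the ring instead of building it. It sets out from bromide 11 through its Grignard reagent 13 and comes back at 24. The coupling partner 1-bromo-3,5-bis(tert-butyldimethylsilyloxy)benzene F1 would be made from commercial 5-bromobenzene-1,3-diol with TBSCl and imidazole. Reagent 13 would be transmetalated with ZnCl2 to the alkylzinc chloride F2 and joined to F1 by Negishi coupling (Pd(OAc)2/SPhos, THF/NMP, 50 °C). This should give 1,3-bis(tert-butyldimethylsilyloxy)-5-[(8Z,15S)-15-(tert-butyldimethylsilyloxy)heptadec-8-en-1-yl]benzene F3, and TBAF would then remove all three silyl groups to give 24.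

Step 10. Hydrogen iodide released on borinate formation may escape the hindered base and add to or isomerise the Z-alkene, and removal of an ethyl group is slower than that of a methyl group, so cleavage may stall. The fallback changes the protecting-group plan so that no O–H is present during dealkylation. It sets out from 21 and comes back at 24. The phenol of 21 would be silylated (TBSCl, imidazole, DMF) to tert-butyl{3-ethoxy-5-[(8Z,15S)-15-(tert-butyldimethylsilyloxy)heptadec-8-en-1-yl]phenoxy}dimethylsilane F4. With 9-I-9-BBN in hexane the ethyl ether should then be cleaved without any protic acid forming, giving the aryl 9-BBN borinate F5. Ethanolamine would convert this into 3-(tert-butyldimethylsilyloxy)-5-[(8Z,15S)-15-(tert-butyldimethylsilyloxy)heptadec-8-en-1-yl]phenol F6. Any silyl loss at this stage is immaterial, because TBAF finally removes both silyl groups to give 24.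

Step 7. Wurtz coupling may occur on the magnesium surface, the basic Grignard reagent may enolise 12 at C4 instead of adding to its carbonyl, and prolonged acid may cost the silyl ether or decompose the strained enone. The fallback replaces magnesium insertion by halogen–metal exchange. It sets out from alcohol 10 and comes back at 15. Alcohol 10 would be converted (I2, PPh3, imidazole, CH2Cl2) into (8Z,15S)-15-(tert-butyldimethylsilyloxy)-1-iodoheptadec-8-ene F7. Iodine–lithium exchange (t-BuLi, 2 equiv, Et2O/pentane, −78 °C) would give the primary alkyllithium F8 without a metal surface. F8 would be added to 12 at −78 °C, and the adduct 14 hydrolysed with cold dilute acid as before to 15.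

**Further compounds**

F1 | step 8 | 1-bromo-3,5-bis(tert-butyldimethylsilyloxy)benzene | CC(C)(C)[Si](C)(C)Oc1cc(Br)cc(O[Si](C)(C)C(C)(C)C)c1
F2 | step 8 | [(8Z,15S)-15-(tert-butyldimethylsilyloxy)heptadec-8-en-1-yl]zinc chloride | CC[C@H](O[Si](C)(C)C(C)(C)C)CCCCC/C=C\CCCCCCC[Zn]Cl
F3 | step 8 | 1,3-bis(tert-butyldimethylsilyloxy)-5-[(8Z,15S)-15-(tert-butyldimethylsilyloxy)heptadec-8-en-1-yl]benzene | CC[C@H](O[Si](C)(C)C(C)(C)C)CCCCC/C=C\CCCCCCCc1cc(O[Si](C)(C)C(C)(C)C)cc(O[Si](C)(C)C(C)(C)C)c1
F4 | step 10 | tert-butyl{3-ethoxy-5-[(8Z,15S)-15-(tert-butyldimethylsilyloxy)heptadec-8-en-1-yl]phenoxy}dimethylsilane | CC[C@H](O[Si](C)(C)C(C)(C)C)CCCCC/C=C\CCCCCCCc1cc(O[Si](C)(C)C(C)(C)C)cc(OCC)c1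
F5 | step 10 | 9-{3-(tert-butyldimethylsilyloxy)-5-[(8Z,15S)-15-(tert-butyldimethylsilyloxy)heptadec-8-en-1-yl]phenoxy}-9-borabicyclo[3.3.1]nonane | CC[C@H](O[Si](C)(C)C(C)(C)C)CCCCC/C=C\CCCCCCCc1cc(OB2C3CCCC2CCC3)cc(O[Si](C)(C)C(C)(C)C)c1
F6 | step 10 | 3-(tert-butyldimethylsilyloxy)-5-[(8Z,15S)-15-(tert-butyldimethylsilyloxy)heptadec-8-en-1-yl]phenol | CC[C@H](O[Si](C)(C)C(C)(C)C)CCCCC/C=C\CCCCCCCc1cc(O)cc(O[Si](C)(C)C(C)(C)C)c1
F7 | step 7 | (8Z,15S)-15-(tert-butyldimethylsilyloxy)-1-iodoheptadec-8-ene | CC[C@H](O[Si](C)(C)C(C)(C)C)CCCCC/C=C\CCCCCCCI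
F8 | step 7 | [(8Z,15S)-15-(tert-butyldimethylsilyloxy)heptadec-8-en-1-yl]lithium | CC[C@H](O[Si](C)(C)C(C)(C)C)CCCCC/C=C\CCCCCCC[Li]
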